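**Strategy**

Atoms are numbered from the acid carbon C1; the 1,2-dioxane is O1–O2–C3–C4–C5–C6 with O1 on C6, and the side chain is C7–C14. The plan cuts O2–C3 and C2–C1 in one stroke. Ring carbon C3 holds peroxide oxygen O2 and, through C2, the carboxyl carbon C1, a 1,2-oxygen/acyl relationship that oxidative carbonylation of a terminal C3=C2 alkene by an internal oxygen nucleophile can write in a single pass. One palladium-mediated operation thus closes the dioxane, attaches the ester arm and sets C3. The precursor is an acyclic tertiary C6 hydroperoxide bearing the C4 ethyl stereocentre, the C3=C2 vinyl group and an acetonide-masked C7–C8 diol, the latent C7 aldehyde for the side chain.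

Key step: step 7

Assumption (step 1): the (R,R) antipode of Taniaphos is taken to deliver the (S)-bromide, by analogy with related γ-substituted allylic bromides; the sense would be confirmed on the first batch, and the (S,S) ligand used if it is reversed.

Remark: the descriptors of 13 and 15 were re-derived from the target and are self-consistent. C7 (R) in 13 fixes the D-(−)-tartrate in step 4. The aldehyde carbon of 17 is C7, carried on C6.

**Route**

Step 1
Reactants: 1 (E)-1,4-dibromobut-2-ene; 2 ethylmagnesium bromide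
Product: 3 (S)-3-(bromomethyl)pent-1-ene
Conditions: CuBr·SMe2 (3 mol%), (R,R)-Taniaphos (3.5 mol%), EtMgBr (1.15 equiv, Et2O), CH2Cl2, −78 °C
Reagents that add atoms: none
Why: Copper-catalysed asymmetric allylic alkylation (SN2′) of an allylic bromide with a Grignard reagent: the chiral copper–diphosphine complex delivers ethyl to the γ-carbon on one alkene face, which sets the future C4 centre, and the homoallylic bromide that remains is no longer an allylic electrophile, so the second C–Br bond should be left alone.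

Step 2
Reactants: 3 (S)-3-(bromomethyl)pent-1-ene; 4 ethyl pent-2-ynoate
Product: 8 ethyl (2E,5R)-3,5-diethylhepta-2,6-dienoate, via Grignard reagent 5 (not isolated), via alkylcopper reagent 6 (not isolated), via alkenylcopper adduct 7 (not isolated)
Conditions: Mg, THF, rt; CuBr·SMe2 (1.0 equiv), THF–Me2S, −45 °C; 4 (0.8 equiv), −78 °C; AcOH, −78 °C
Reagents that add atoms: none
Why: Syn carbocupration (conjugate addition of a monoalkylcopper reagent) of the 2-alkynoate puts the alkyl group and copper on the same side, and protonation of the alkenylcopper at −78 °C with retention should leave the C6 ethyl cis to the ester, i.e. the (2E) geometry; the C4 centre is β to the metal and is not touched.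

Step 3
Reactants: 8 ethyl (2E,5R)-3,5-diethylhepta-2,6-dienoate
Product: 9 (2E,5R)-3,5-diethylhepta-2,6-dien-1-ol
Conditions: i-Bu2AlH (2.2 equiv), CH2Cl2, −78 → 0 °C; aq. KNaC4H4O6
Reagents that add atoms: none
Why: Hydride 1,2-reduction of an α,β-unsaturated ester by i-Bu2AlH should give the allylic alcohol with the alkene geometry and the remote stereocentre unchanged.

Step 4
Reactants: 9 (2E,5R)-3,5-diethylhepta-2,6-dien-1-ol
Product: 10 [(2R,3R)-3-ethyl-3-[(2R)-2-ethylbut-3-en-1-yl]oxiran-2-yl]methanol
Conditions: Ti(Oi-Pr)4 (10 mol%), D-(−)-diethyl tartrate (12 mol%), t-BuOOH (2 equiv), 4 Å MS, CH2Cl2, −20 °C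
Reagents that add atoms: tert-butyl hydroperoxide, CC(C)(C)OO
Why: Sharpless asymmetric epoxidation: only the allylic alcohol binds the titanium tartrate, so the terminal alkene is spared, and with the D-(−)-tartrate oxygen is delivered to the face that gives the (2R,3R)-epoxide (C7 R, C6 R), the C6 configuration that inversion in step 5 turns into the required one.

Step 5
Reactants: 10 [(2R,3R)-3-ethyl-3-[(2R)-2-ethylbut-3-en-1-yl]oxiran-2-yl]methanol
Product: 11 (2R,3S,5R)-3,5-diethyl-3-hydroperoxyhept-6-ene-1,2-diol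
Conditions: H2O2 (ca. 2 M in Et2O, 8 equiv), H3PMo12O40 (5 mol%), Et2O, 0 °C → rt
Reagents that add atoms: hydrogen peroxide, OO
Why: Acid-catalysed perhydrolysis of an epoxide (molybdenum-activated ring opening by H2O2): the nucleophile should enter at the tertiary carbon C6, which carries the developing positive charge best, anti to the departing epoxide oxygen, so that C6 is inverted to the (S)-hydroperoxide while C7 keeps its oxygen and configuration.

Step 6
Reactants: 11 (2R,3S,5R)-3,5-diethyl-3-hydroperoxyhept-6-ene-1,2-diol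
Product: 13 (3R,5S)-5-[(4R)-2,2-dimethyl-1,3-dioxolan-4-yl]-3-ethyl-5-hydroperoxyhept-1-ene, via peroxyketal acetonide 12 (not isolated)
Conditions: 2-methoxypropene (3 equiv), PPTS (5 mol%), CH2Cl2, 0 °C; then MeOH, 0 °C; Et3N
Reagents that add atoms: 2-methoxypropene, COC(C)=C
Why: Kinetic acetonide formation with an enol ether: the primary C8 hydroxyl is ketalised first and its oxocarbenium ion is closed by the C7 hydroxyl to the five-membered dioxolane, while the hydroperoxide is capped only as an acyclic peroxyketal, which ionises with loss of the hydroperoxide far more readily than the cyclic acetonide and should therefore be removed selectively by brief acid methanolysis.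

Step 7
Reactants: 13 (3R,5S)-5-[(4R)-2,2-dimethyl-1,3-dioxolan-4-yl]-3-ethyl-5-hydroperoxyhept-1-ene; 14 carbon monoxide
Product: 15 methyl 2-[(3S,4R,6S)-6-[(4R)-2,2-dimethyl-1,3-dioxolan-4-yl]-4,6-diethyl-1,2-dioxan-3-yl]acetate
Conditions: PdCl2(MeCN)2 (10 mol%), p-benzoquinone (2 equiv), NaOAc (1 equiv), CO (1 atm), MeOH–CH2Cl2 (1:1), 0 °C → rt
Reagents that add atoms: methanol (CH3OH), CO
Why: Proposed new method: divalent palladium binds the C3=C2 alkene and the C6 hydroperoxide adds through its terminal oxygen O2 to C3 (peroxypalladation), giving a C2–palladium σ-bond that under CO should insert carbon monoxide faster than it loses a β-hydrogen; methanolysis of the acylpalladium releases the methyl ester and zerovalent palladium, which benzoquinone returns to the divalent state. The closest known reaction types are the palladium-catalysed alkoxycarbonylative cyclisation of hydroxy alkenes to tetrahydropyranylacetates (Semmelhack type) and the palladium-catalysed Wacker-type cyclisation of unsaturated hydroperoxides to 1,2-dioxanes; their union on one substrate is the untested part. The 1,2-dioxane closes 6-exo-trig through a chair. C3 is set by that chair: the C4 and C6 ethyl groups are cis and must both sit equatorial, which places the dioxolanyl group axial on C6 and the alkene terminus C2 equatorial on C3, so the C3–C2 bond ends trans to the C4 ethyl, i.e. (3S). The step needs O2 to be the only nucleophile and carbonylation to beat both β-hydride loss and oxygen transfer from the hydroperoxide to CO: the acetonide removes both hydroxyl competitors and the NaOAc buffer keeps it in place in methanol, the terminal alkene gives a primary alkylpalladium that carbonylates readily, and C6 has no hydrogen, so base-type peroxide fragmentation cannot start there.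

Step 8
Reactants: 15 methyl 2-[(3S,4R,6S)-6-[(4R)-2,2-dimethyl-1,3-dioxolan-4-yl]-4,6-diethyl-1,2-dioxan-3-yl]acetate
Product: 17 methyl 2-[(3S,4R,6S)-4,6-diethyl-6-formyl-1,2-dioxan-3-yl]acetate, via diol 16 (not isolated)
Conditions: H5IO6 (2.5 equiv), EtOAc, 0 °C → rt
Reagents that add atoms: none
Why: One-pot acetonide hydrolysis and Malaprade glycol cleavage: periodic acid is acidic enough to open the terminal acetonide and then cleaves the C7–C8 diol to the C7 aldehyde, which cannot epimerise because C6 is quaternary; the dialkyl peroxide and the ester are inert to periodate.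

Step 9
Reactants: 18 (E)-pent-2-enal; 19 diethylzinc
Product: 20 (3R,4E)-hept-4-en-3-ol
Conditions: (2R)-(+)-3-exo-morpholinoisoborneol (4 mol%), Et2Zn (1.5 equiv), hexane–toluene, 0 °C; 1 M HCl
Reagents that add atoms: none
Why: Amino-alcohol-catalysed enantioselective 1,2-addition of diethylzinc to an aldehyde (Noyori type): the chiral zinc aminoalkoxide should deliver ethyl to one face of the enal carbonyl, and the (2R) ligand antipode, mirror image of the one that gives (S)-carbinols, gives the (R)-carbinol.

Step 10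
Reactants: 20 (3R,4E)-hept-4-en-3-ol; 21 triethyl orthoacetate
Product: 22 ethyl (3R,4E)-3-ethylhept-4-enoate
Conditions: MeC(OEt)3 (5 equiv), EtCO2H (5 mol%), 140 °C, EtOH distilled off
Reagents that add atoms: none
Why: Johnson–Claisen rearrangement: the ketene acetal formed in situ rearranges through a chair with the carbinol ethyl group equatorial, so the C–O chirality is relayed suprafacially to the new C9–C10 bond, setting C10 (R) and the (E)-C11=C12 alkene in the same event.

Step 11
Reactants: 22 ethyl (3R,4E)-3-ethylhept-4-enoate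
Product: 23 (3R,4E)-3-ethylhept-4-en-1-ol
Conditions: LiAlH4, Et2O, 0 °C
Reagents that add atoms: none
Why: Hydride reduction of the ester to the primary alcohol with LiAlH4; the isolated alkene and the C10 centre are not affected.

Step 12
Reactants: 23 (3R,4E)-3-ethylhept-4-en-1-ol
Product: 24 (3E,5R)-5-ethyl-7-iodohept-3-ene
Conditions: I2, PPh3, imidazole, CH2Cl2, 0 °C → rt
Reagents that add atoms: iodine (I2), [I][I]
Why: Appel-type iodination (Garegg–Samuelsson conditions): the primary alcohol is activated as an alkoxyphosphonium ion and displaced by iodide in an SN2 reaction at C8, two carbons away from the stereocentre.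

Step 13
Reactants: 24 (3E,5R)-5-ethyl-7-iodohept-3-ene
Product: 25 [(3R,4E)-3-ethylhept-4-en-1-yl]triphenylphosphonium iodide
Conditions: PPh3, MeCN, 80 °C
Reagents that add atoms: triphenylphosphine, c1ccc(cc1)P(c1ccccc1)c1ccccc1
Why: SN2 quaternisation of triphenylphosphine by the primary iodide should give the Wittig salt.

Step 14
Reactants: 17 methyl 2-[(3S,4R,6S)-4,6-diethyl-6-formyl-1,2-dioxan-3-yl]acetate; 25 [(3R,4E)-3-ethylhept-4-en-1-yl]triphenylphosphonium iodide
Product: 29 methyl 2-[(3S,4R,6S)-4,6-diethyl-6-[(1Z,4R,5E)-4-ethyl-2-iodoocta-1,5-dien-1-yl]-1,2-dioxan-3-yl]acetate, via ylide 26 (not isolated), via iodophosphonium salt 27 (not isolated), via iodo ylide 28 (not isolated)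
Conditions: 25 (2.5 equiv), NaN(SiMe3)2, THF, −20 °C; I2, −78 °C; NaN(SiMe3)2, −20 °C; 17, −78 → −20 °C
Reagents that add atoms: iodine (I2), [I][I]
Why: α-Iodo Wittig olefination (Stork–Zhao olefination extended to substituted ylides): the ylide is iodinated and deprotonated again, and the resulting non-stabilised α-iodo ylide should add to the aldehyde under kinetic control through the cis-oxaphosphetane, placing iodine cis to C6 in the (Z)-iodoalkene; low temperature and the high electrophilicity of the aldehyde should let olefination outrun deprotonation at C2.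

Step 15
Reactants: 29 methyl 2-[(3S,4R,6S)-4,6-diethyl-6-[(1Z,4R,5E)-4-ethyl-2-iodoocta-1,5-dien-1-yl]-1,2-dioxan-3-yl]acetate; 19 diethylzinc
Product: 30 methyl 2-[(3S,4R,6S)-6-[(1E,4R,5E)-2,4-diethylocta-1,5-dien-1-yl]-4,6-diethyl-1,2-dioxan-3-yl]acetate
Conditions: Et2Zn (2 equiv), Pd(t-Bu3P)2 (5 mol%), THF, 0 °C → rt
Reagents that add atoms: none
Why: Negishi cross-coupling: oxidative addition of zerovalent palladium to the C–I bond, transmetallation from zinc and reductive elimination all proceed with retention at the alkene, so ethyl replaces iodine cis to C6 and the (7E) trisubstituted alkene results; the bulky electron-rich phosphine should make reductive elimination faster than β-hydride loss from the ethyl group and allows a temperature at which the O–O bond is left alone.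

Step 16
Reactants: 30 methyl 2-[(3S,4R,6S)-6-[(1E,4R,5E)-2,4-diethylocta-1,5-dien-1-yl]-4,6-diethyl-1,2-dioxan-3-yl]acetate
Product: 31 2-[(3S,4R,6S)-6-[(1E,4R,5E)-2,4-diethylocta-1,5-dien-1-yl]-4,6-diethyl-1,2-dioxan-3-yl]acetic acid
Conditions: LiOH (3 equiv), THF–H2O (3:1), 0 °C → rt; 1 M HCl to pH 3, 0 °C
Reagents that add atoms: lithium hydroxide, [Li+].[OH-]
Why: Saponification of the methyl ester with LiOH at or below room temperature, conditions that 3,6-dialkyl-1,2-dioxanes tolerate, followed by mild acidification should give the acid without opening the β-peroxy ester.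

**Compound list**

1 | (E)-1,4-dibromobut-2-ene | BrC/C=C/CBr | starting material
2 | ethylmagnesium bromide | CC[Mg]Br | starting material
3 | (S)-3-(bromomethyl)pent-1-ene | BrC[C@@H](CC)C=C | intermediate
4 | ethyl pent-2-ynoate | CCC#CC(=O)OCC | starting material
5 | [(2S)-2-ethylbut-3-en-1-yl]magnesium bromide (Grignard reagent) | Br[Mg]C[C@@H](CC)C=C | intermediate
6 | [(2S)-2-ethylbut-3-en-1-yl]copper (alkylcopper reagent) | [Cu]C[C@@H](CC)C=C | intermediate
7 | ethyl (2Z,5R)-2-cuprio-3,5-diethylhepta-2,6-dienoate (alkenylcopper adduct) | CCOC(=O)/C([Cu])=C(CC)/C[C@@H](CC)C=C | intermediate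
8 | ethyl (2E,5R)-3,5-diethylhepta-2,6-dienoate | CCOC(=O)/C=C(CC)/C[C@@H](CC)C=C | intermediate
9 | (2E,5R)-3,5-diethylhepta-2,6-dien-1-ol | OC/C=C(CC)/C[C@@H](CC)C=C | intermediate
10 | [(2R,3R)-3-ethyl-3-[(2R)-2-ethylbut-3-en-1-yl]oxiran-2-yl]methanol | OC[C@H]1O[C@]1(CC)C[C@@H](CC)C=C | intermediate
11 | (2R,3S,5R)-3,5-diethyl-3-hydroperoxyhept-6-ene-1,2-diol | OC[C@@H](O)[C@](OO)(CC)C[C@@H](CC)C=C | intermediate
12 | (4R)-4-[(3S,5R)-5-ethyl-3-[(2-methoxypropan-2-yl)peroxy]hept-6-en-3-yl]-2,2-dimethyl-1,3-dioxolane (peroxyketal acetonide) | CC1(C)OC[C@@H](O1)[C@](OOC(C)(C)OC)(CC)C[C@@H](CC)C=C | intermediate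
13 | (3R,5S)-5-[(4R)-2,2-dimethyl-1,3-dioxolan-4-yl]-3-ethyl-5-hydroperoxyhept-1-ene | CC1(C)OC[C@@H](O1)[C@](OO)(CC)C[C@@H](CC)C=C | intermediate
14 | carbon monoxide | [C-]#[O+] | starting material
15 | methyl 2-[(3S,4R,6S)-6-[(4R)-2,2-dimethyl-1,3-dioxolan-4-yl]-4,6-diethyl-1,2-dioxan-3-yl]acetate | CC1(C)OC[C@@H](O1)[C@]2(CC)C[C@@H](CC)[C@H](CC(=O)OC)OO2 | intermediate
16 | methyl 2-[(3S,4R,6S)-6-[(1R)-1,2-dihydroxyethyl]-4,6-diethyl-1,2-dioxan-3-yl]acetate (diol) | OC[C@@H](O)[C@]1(CC)C[C@@H](CC)[C@H](CC(=O)OC)OO1 | intermediate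
17 | methyl 2-[(3S,4R,6S)-4,6-diethyl-6-formyl-1,2-dioxan-3-yl]acetate | O=C[C@]1(CC)C[C@@H](CC)[C@H](CC(=O)OC)OO1 | intermediate
18 | (E)-pent-2-enal | CC/C=C/C=O | starting material
19 | diethylzinc | CC[Zn]CC | starting material
20 | (3R,4E)-hept-4-en-3-ol | CC/C=C/[C@H](O)CC | intermediate
21 | triethyl orthoacetate | CCOC(C)(OCC)OCC | starting material
22 | ethyl (3R,4E)-3-ethylhept-4-enoate | CCOC(=O)C[C@@H](CC)/C=C/CC | intermediate
23 | (3R,4E)-3-ethylhept-4-en-1-ol | OCC[C@@H](CC)/C=C/CC | intermediate
24 | (3E,5R)-5-ethyl-7-iodohept-3-ene | ICC[C@@H](CC)/C=C/CC | intermediate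
25 | [(3R,4E)-3-ethylhept-4-en-1-yl]triphenylphosphonium iodide | CC/C=C/[C@H](CC)CC[P+](c1ccccc1)(c1ccccc1)c1ccccc1.[I-] | intermediate
26 | [(3R,4E)-3-ethylhept-4-en-1-ylidene]triphenyl-λ5-phosphane (ylide) | CC/C=C/[C@H](CC)CC=P(c1ccccc1)(c1ccccc1)c1ccccc1 | intermediate
27 | [(3R,4E)-3-ethyl-1-iodohept-4-en-1-yl]triphenylphosphonium iodide (iodophosphonium salt, both C1 epimers) | CC/C=C/[C@H](CC)CC(I)[P+](c1ccccc1)(c1ccccc1)c1ccccc1.[I-] | intermediate
28 | [(3R,4E)-3-ethyl-1-iodohept-4-en-1-ylidene]triphenyl-λ5-phosphane (iodo ylide) | CC/C=C/[C@H](CC)CC(I)=P(c1ccccc1)(c1ccccc1)c1ccccc1 | intermediate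
29 | methyl 2-[(3S,4R,6S)-4,6-diethyl-6-[(1Z,4R,5E)-4-ethyl-2-iodoocta-1,5-dien-1-yl]-1,2-dioxan-3-yl]acetate | CC/C=C/[C@H](CC)C/C(I)=C/[C@]1(CC)C[C@@H](CC)[C@H](CC(=O)OC)OO1 | intermediate
30 | methyl 2-[(3S,4R,6S)-6-[(1E,4R,5E)-2,4-diethylocta-1,5-dien-1-yl]-4,6-diethyl-1,2-dioxan-3-yl]acetate | CC/C=C/[C@H](CC)C/C(=C/[C@]1(CC)C[C@@H](CC)[C@H](CC(=O)OC)OO1)CC | intermediate
31 | 2-[(3S,4R,6S)-6-[(1E,4R,5E)-2,4-diethylocta-1,5-dien-1-yl]-4,6-diethyl-1,2-dioxan-3-yl]acetic acid (CNP0398571.2) | CC/C=C/[C@H](CC)C/C(=C/[C@]1(CC)C[C@@H](CC)[C@H](CC(=O)O)OO1)CC | target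

**Count and risk**

Total: 16 steps. Longest linear sequence: 11 steps (steps 1–8, then 14–16); the side-chain branch (steps 9–13) joins at step 14.

Steps most likely to fail:

Step 7. The hydroperoxide may be deoxygenated by palladium and CO before it cyclises, the alkylpalladium may lose a β-hydrogen instead of inserting CO, or the acetonide may be lost in methanol so that a freed hydroxyl cyclises in place of the peroxide oxygen. The fallback sets out from 12, isolated by stopping step 6 before the methanol stage. Cross-metathesis with methyl acrylate (second-generation Hoveyda–Grubbs catalyst, CH2Cl2, 40 °C; dialkyl peroxides and peroxyketals tolerate ruthenium carbenes) should give methyl (2E,4R,6S)-6-[(4R)-2,2-dimethyl-1,3-dioxolan-4-yl]-4-ethyl-6-[(2-methoxypropan-2-yl)peroxy]oct-2-enoate F1. PPTS in MeOH at 0 °C then frees the hydroperoxide to give methyl (2E,4R,6S)-6-[(4R)-2,2-dimethyl-1,3-dioxolan-4-yl]-4-ethyl-6-hydroperoxyoct-2-enoate F2. Catalytic Et2NH in CF3CH2OH closes the ring by 6-exo oxa-Michael addition of the hydroperoxide to the enoate, a known way to 1,2-dioxan-3-ylacetates; the addition is reversible and should settle on the isomer with the C3 and C4 substituents both equatorial. This comes back to the route at 15.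

Step 14. Addition of the bulky α-iodo ylide to the α-quaternary aldehyde may be slow, the basic ylide may open the β-peroxy ester by elimination, and Z selectivity may be incomplete. The fallback sets out from 17 and from 3 and introduces the two C8 substituents by cross-coupling instead. Ramirez olefination (CBr4, PPh3, Zn, CH2Cl2, 0 °C) should give methyl 2-[(3S,4R,6S)-6-(2,2-dibromoethenyl)-4,6-diethyl-1,2-dioxan-3-yl]acetate F3. Separately, cross-metathesis of 3 with (E)-hex-3-ene (second-generation Grubbs catalyst) should give (3E,5S)-5-(bromomethyl)hept-3-ene F4, which has the C10 configuration because C4 and C10 carry the same substituent pattern; zinc dust with LiCl in THF converts it into [(2S,3E)-2-ethylhex-3-en-1-yl]zinc bromide F5. Trans-selective Negishi monoalkylation of F3 with F5 (PdCl2(DPEphos), THF, 0 °C), in which the bromine trans to C6 reacts first, should give methyl 2-[(3S,4R,6S)-6-[(1Z,4R,5E)-2-bromo-4-ethylocta-1,5-dien-1-yl]-4,6-diethyl-1,2-dioxan-3-yl]acetate F6. Ethylation of F6 under the conditions of step 15 comes back to the route at 30.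

Step 6. The hydroperoxide and the C7 hydroxyl may capture the acetone unit together as a 1,2,4-trioxane instead of the C7/C8 diol as a dioxolane, or the acetonide may be partly lost while the peroxyketal is methanolysed. The fallback sets out from 11 and replaces the ketal by silyl protection. TBSOTf and 2,6-lutidine (CH2Cl2, −78 → 0 °C) silylate all three oxygens to give (2R,3S,5R)-1,2-bis[(tert-butyldimethylsilyl)oxy]-3-[(tert-butyldimethylsilyl)peroxy]-3,5-diethylhept-6-ene F7. K2CO3 in MeOH at 0 °C should cleave only the silicon–peroxide bond, the hydroperoxide anion being much the better leaving group, to give (2R,3S,5R)-1,2-bis[(tert-butyldimethylsilyl)oxy]-3,5-diethyl-3-hydroperoxyhept-6-ene F8. The conditions of step 7 convert F8 into methyl 2-[(3S,4R,6S)-6-[(1R)-1,2-bis[(tert-butyldimethylsilyl)oxy]ethyl]-4,6-diethyl-1,2-dioxan-3-yl]acetate F9. HF·pyridine in THF removes both silyl ethers and comes back to the route at 16, which NaIO4 in aqueous THF cleaves to 17.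

Further compounds
F1 | step 7 | methyl (2E,4R,6S)-6-[(4R)-2,2-dimethyl-1,3-dioxolan-4-yl]-4-ethyl-6-[(2-methoxypropan-2-yl)peroxy]oct-2-enoate | CC1(C)OC[C@@H](O1)[C@](OOC(C)(C)OC)(CC)C[C@@H](CC)/C=C/C(=O)OC
F2 | step 7 | methyl (2E,4R,6S)-6-[(4R)-2,2-dimethyl-1,3-dioxolan-4-yl]-4-ethyl-6-hydroperoxyoct-2-enoate | CC1(C)OC[C@@H](O1)[C@](OO)(CC)C[C@@H](CC)/C=C/C(=O)OC
F3 | step 14 | methyl 2-[(3S,4R,6S)-6-(2,2-dibromoethenyl)-4,6-diethyl-1,2-dioxan-3-yl]acetate | BrC(Br)=C[C@]1(CC)C[C@@H](CC)[C@H](CC(=O)OC)OO1
F4 | step 14 | (3E,5S)-5-(bromomethyl)hept-3-ene | BrC[C@@H](CC)/C=C/CC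
F5 | step 14 | [(2S,3E)-2-ethylhex-3-en-1-yl]zinc bromide | Br[Zn]C[C@@H](CC)/C=C/CC
F6 | step 14 | methyl 2-[(3S,4R,6S)-6-[(1Z,4R,5E)-2-bromo-4-ethylocta-1,5-dien-1-yl]-4,6-diethyl-1,2-dioxan-3-yl]acetate | CC/C=C/[C@H](CC)C/C(Br)=C/[C@]1(CC)C[C@@H](CC)[C@H](CC(=O)OC)OO1
F7 | step 6 | (2R,3S,5R)-1,2-bis[(tert-butyldimethylsilyl)oxy]-3-[(tert-butyldimethylsilyl)peroxy]-3,5-diethylhept-6-ene | CC(C)(C)[Si](C)(C)OC[C@@H](O[Si](C)(C)C(C)(C)C)[C@](OO[Si](C)(C)C(C)(C)C)(CC)C[C@@H](CC)C=C
F8 | step 6 | (2R,3S,5R)-1,2-bis[(tert-butyldimethylsilyl)oxy]-3,5-diethyl-3-hydroperoxyhept-6-ene | CC(C)(C)[Si](C)(C)OC[C@@H](O[Si](C)(C)C(C)(C)C)[C@](OO)(CC)C[C@@H](CC)C=C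
F9 | step 6 | methyl 2-[(3S,4R,6S)-6-[(1R)-1,2-bis[(tert-butyldimethylsilyl)oxy]ethyl]-4,6-diethyl-1,2-dioxan-3-yl]acetate | CC(C)(C)[Si](C)(C)OC[C@@H](O[Si](C)(C)C(C)(C)C)[C@]1(CC)C[C@@H](CC)[C@H](CC(=O)OC)OO1
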